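The chair laid the three flasks before the meeting with these constants, charges and questions.

    third reagent + intermediate B → target (k1 = 5.32 × 10⁻⁴ L mol⁻¹ s⁻¹, Ea1 = 93.0 kJ mol⁻¹)
    substrate + partner → intermediate A (k2 = 1.96 × 10⁻⁵ L mol⁻¹ s⁻¹, Ea2 = 87.0 kJ mol⁻¹)
    partner + protic impurity → quenched reagent (k3 = 0.00215 L mol⁻¹ s⁻¹, Ea3 = 81.0 kJ mol⁻¹)
    second reagent + intermediate A → intermediate B (k4 = 4.65 × 10⁻⁴ L mol⁻¹ s⁻¹, Ea4 = 73.0 kJ mol⁻¹)
    (constants at 80 °C)

the same everywhere: substrate 0.20 M; partner 1.00 M; second reagent 0.220 M; third reagent 0.140 M; protic impurity 0.0200 M; time 3.0 d

| charge | temperature |
|---|---|
| ochre | 80 °C |
| green | 30 °C |
| amber | 55 °C |

- the list of constants is for 80 °C, to be carried to other temperatures by the activation energies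

1. which flask leads in amount of target, in percent of the substrate charged ("all alike" within 1.5 percentage points) (ochre / green / amber / all alike)
2. how much target is there at the end, in percent of the substrate charged: ochre
3. how much target is there at the end, in percent of the substrate charged: green
4. how much target is there at the end, in percent of the substrate charged: amber

The process lead asked that the charges be balanced before any rate was discussed. She pointed out that third reagent appears in one arrow, the one that makes target, mole for mole, so in a closed flask the target formed plus the third reagent left equals the third reagent charged. She therefore proposed a ceiling C, defined as third reagent charged over substrate charged, which here is 70.0%; target, in percent of the substrate charged, is C less whatever third reagent remains on that scale. The amount of third reagent, 0.140 M, is smaller than the substrate and second reagent charges, and smaller than the 0.980 M of partner that the protic impurity can leave, so she called it the limiting reagent.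

The kineticist replied that a ceiling says nothing about arriving there in 3.0 d. She took the step from substrate to intermediate A and held partner at its charge, which makes the step pseudo-first-order, and wrote the substrate half-life as ln(2) over the constant times partner. At 80 °C this is 0.409 d, so ochre has 7.33 half-lives in hand. Carried by the activation energy, it becomes 3.91 d in amber and 54.3 d in green.

She added that target has to come through this step and that partner falls from its charge, so the substrate turned on this reckoning bounds the target from above. The later steps were not reckoned. The meeting minuted ochre close under C at 70.0%, green below 3.76%, and ochre in the lead. For amber it minuted no estimate of target, only that the substrate turned on this reckoning is 41.2%.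

The forecast gave 69.8% for ochre, 13.2% for amber and 0.024% for green, with ochre leading, and said of amber and green that “the slow first step and the lag through two intermediates dominate”.

The simulation gives 69.6% for ochre, 13.3% for amber and 0.0249% for green, with ochre leading.

In ochre the balance closes: the 0.57% of third reagent left at 3.00 d takes C down to 69.6%, the target found. The neighbouring flask is ochre with substrate cut to 0.12 M, and there C comes to 117%. Third reagent now exceeds substrate, so the limiting reagent changes and the ceiling falls back to the substrate charge itself, 100 percent. That flask ends with 93.9% target, 1.11% of substrate left, and 20% of its third reagent unused.

Its constants were set for the occasion; the rest is arithmetic.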